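The trimethylcyclohexene ring (C26'–C31') is made by closing it at its own olefin. The trisubstituted C27'=C28' bond is not conjugated and sits next to the stereocentre C26' and the quaternary C31'. Ring-closing metathesis of an acyclic diene forms this bond and the six-membered ring in one neutral operation, so the olefin cannot migrate and C26' cannot epimerise. The precursor is a benzyl-protected 2-isopropenyl-3,3-dimethylhept-6-en-1-ol whose C26' centre comes from an oxazolidinone-directed alkoxymethylation. The cyclised unit is then linked as a sulfone to a 1,12-difunctional farnesyl unit and to a chiral-pool spacer carrying the masked naphthoquinone.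

Key step: step 7

Remark: locants run along the side chain from the quinone (C1'–C25') into the ring (C26' CH, C27' C-methyl, C28' =CH, C29', C30', C31' CMe2); the sulfonyl-bearing carbons C25' and C12' in 20–22 and 42 are formed as epimer mixtures, which is without consequence because both become CH2 in step 29.

Remark: diene 10 carries the descriptor R although its C26' geometry is that of the S-configured ring in 11 and in the target, because C31' outranks the isopropenyl carbon before ring closure and the ring carbon C27' outranks C31' after it.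

Step 1
Reactants: 1 (4S)-4-benzyl-1,3-oxazolidin-2-one; 2 3-methylbut-2-enoyl chloride
Product: 4 (4S)-4-benzyl-3-(3-methylbut-2-enoyl)-1,3-oxazolidin-2-one, via N-lithio oxazolidinone 3 (not isolated)
Conditions: n-BuLi, THF, −78 °C; then 2, −78 °C to 0 °C
Reagents that add atoms: none
Why: N-acylation of the lithiated oxazolidinone by the acid chloride (acyl substitution); deprotonating first avoids amine bases, which would deconjugate the senecioyl unit through a vinylketene.

Step 2
Reactants: 4 (4S)-4-benzyl-3-(3-methylbut-2-enoyl)-1,3-oxazolidin-2-one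
Product: 5 (4S)-4-benzyl-3-(3,3-dimethylhept-6-enoyl)-1,3-oxazolidin-2-one
Conditions: CH2=CHCH2CH2MgBr, CuBr·SMe2, THF/Me2S, −40 °C to 0 °C; NH4Cl
Reagents that add atoms: but-3-enylmagnesium bromide (C=CCC[Mg]Br)
Why: Copper-mediated conjugate addition of a Grignard reagent to an N-enoyl oxazolidinone; the imide resists 1,2-attack and the organocopper species adds to the β,β-disubstituted carbon, creating the non-stereogenic quaternary C31'.

Step 3
Reactants: 5 (4S)-4-benzyl-3-(3,3-dimethylhept-6-enoyl)-1,3-oxazolidin-2-one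
Product: 7 (4S)-4-benzyl-3-{(2R)-2-[(benzyloxy)methyl]-3,3-dimethylhept-6-enoyl}-1,3-oxazolidin-2-one, via chlorotitanium enolate 6 (not isolated)
Conditions: TiCl4, i-Pr2NEt, CH2Cl2, 0 °C; then BnOCH2Cl, 0 °C
Reagents that add atoms: benzyl chloromethyl ether (ClCOCc1ccccc1)
Why: Evans titanium-enolate alkylation, in which the chelated Z-enolate is attacked by the small oxocarbenium-type electrophile on the face opposite the C4 benzyl group, setting C26' (2R in 7, the geometry of the target); the benzyl ether arrives with the electrophile and should withstand TiCl4, MeLi and the ruthenium carbene.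

Step 4
Reactants: 7 (4S)-4-benzyl-3-{(2R)-2-[(benzyloxy)methyl]-3,3-dimethylhept-6-enoyl}-1,3-oxazolidin-2-one
Product: 8 (2R)-2-[(benzyloxy)methyl]-3,3-dimethylhept-6-enoic acid
Conditions: LiOH, 30% H2O2, THF/H2O, 0 °C; Na2SO3; HCl
Reagents that add atoms: hydrogen peroxide (OO)
Why: Hydroperoxide cleavage of the imide, in which LiOOH attacks the exocyclic carbonyl even when it is hindered, should release the acid without epimerisation and return the auxiliary.

Step 5
Reactants: 8 (2R)-2-[(benzyloxy)methyl]-3,3-dimethylhept-6-enoic acid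
Product: 9 (3R)-3-[(benzyloxy)methyl]-4,4-dimethyloct-7-en-2-one
Conditions: MeLi (3 equiv), Et2O, 0 °C; inverse quench into cold 1 M HCl
Reagents that add atoms: methyllithium ([Li]C)
Why: Ketone synthesis from a carboxylic acid and an organolithium; the dilithium gem-diolate persists until hydrolysis, so a second addition is excluded and the non-enolisable intermediate shields C26'.

Step 6
Reactants: 9 (3R)-3-[(benzyloxy)methyl]-4,4-dimethyloct-7-en-2-one
Product: 10 benzyl (2R)-3,3-dimethyl-2-(prop-1-en-2-yl)hept-6-en-1-yl ether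
Conditions: Zn, CH2Br2, TiCl4, THF/CH2Cl2, 0 °C to rt
Reagents that add atoms: dibromomethane (BrCBr)
Why: Takai–Lombardo methylenation; the titanium–zinc methylene reagent is non-basic, so the enolisable β-alkoxy ketone should be converted into the isopropenyl group with C26' intact.

Step 7
Reactants: 10 benzyl (2R)-3,3-dimethyl-2-(prop-1-en-2-yl)hept-6-en-1-yl ether
Product: 11 benzyl [(1S)-2,6,6-trimethylcyclohex-2-en-1-yl]methyl ether
Conditions: second-generation Grubbs catalyst RuCl2(=CHPh)(H2IMes)(PCy3) (5 mol%), 1,4-benzoquinone (10 mol%), CH2Cl2 (0.01 M), 40 °C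
Reagents that add atoms: none
Why: Ring-closing olefin metathesis: the ruthenium benzylidene exchanges onto the unhindered monosubstituted olefin to give an alkylidene at C28', which undergoes [2+2] cycloaddition with the isopropenyl olefin at C27' and cycloreverts with loss of ethylene. The closest known reaction type is the closure of a 1,1-disubstituted onto a monosubstituted olefin to a trisubstituted cyclohexene with this catalyst class. The ring C26'–C31' closes by forming C27'=C28' as its sixth bond, and the gem-dimethyl group at C31' favours the folded conformer that brings the two olefins together. No stereocentre is created, and C26' passes through unchanged because the medium contains neither acid nor base. The step needs the olefin to stay at C27'=C28' and ring closure to outrun intermolecular cross-metathesis; this is secured by high dilution, by the presence of only two olefins in 10 and by benzoquinone, which intercepts ruthenium hydrides that would cause olefin migration.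

Step 8
Reactants: 11 benzyl [(1S)-2,6,6-trimethylcyclohex-2-en-1-yl]methyl ether
Product: 12 [(1S)-2,6,6-trimethylcyclohex-2-en-1-yl]methanol
Conditions: Li, NH3(l)/THF, −78 °C; NH4Cl
Reagents that add atoms: none
Why: Dissolving-metal debenzylation (reductive cleavage of the benzylic C–O bond); the isolated trisubstituted olefin is not reduced under these conditions.

Step 9
Reactants: 12 [(1S)-2,6,6-trimethylcyclohex-2-en-1-yl]methanol
Product: 13 phenyl [(1S)-2,6,6-trimethylcyclohex-2-en-1-yl]methyl sulfide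
Conditions: PhSSPh, n-Bu3P, pyridine, rt to 50 °C
Reagents that add atoms: diphenyl disulfide (c1ccc(SSc2ccccc2)cc1)
Why: Hata reaction (alkoxyphosphonium formation, then SN2 displacement by thiophenolate) should convert the hindered primary alcohol without acid that could move the ring olefin.

Step 10
Reactants: 13 phenyl [(1S)-2,6,6-trimethylcyclohex-2-en-1-yl]methyl sulfide
Product: 14 phenyl [(1S)-2,6,6-trimethylcyclohex-2-en-1-yl]methyl sulfone
Conditions: (NH4)6Mo7O24·4H2O (5 mol%), 30% H2O2, EtOH, 0 °C to rt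
Reagents that add atoms: hydrogen peroxide (OO)
Why: Molybdate-catalysed peroxide oxidation of a sulfide to the sulfone, which is chemoselective for sulfur over a trisubstituted olefin.

Step 11
Reactants: 15 (2E,6E)-farnesol
Product: 16 (2E,6E)-farnesyl tert-butyldimethylsilyl ether
Conditions: TBSCl, imidazole, DMF, rt
Reagents that add atoms: tert-butyldimethylsilyl chloride (CC(C)(C)[Si](C)(C)Cl)
Why: Silylation of the primary allylic alcohol; unlike an ester, the silyl ether is inert to the lithiated sulfone of step 14.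

Step 12
Reactants: 16 (2E,6E)-farnesyl tert-butyldimethylsilyl ether
Product: 17 (2E,6E,10E)-12-[(tert-butyldimethylsilyl)oxy]-2,6,10-trimethyldodeca-2,6,10-trien-1-ol
Conditions: SeO2 (10 mol%), t-BuOOH, salicylic acid (10 mol%), CH2Cl2, 0 °C to rt
Reagents that add atoms: tert-butyl hydroperoxide (CC(C)(C)OO)
Why: SeO2-catalysed allylic oxidation (ene reaction, then [2,3]-sigmatropic shift) favours the E-methyl group of the terminal gem-dimethyl olefin and should give the (E)-allylic alcohol that becomes C24'.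

Step 13
Reactants: 17 (2E,6E,10E)-12-[(tert-butyldimethylsilyl)oxy]-2,6,10-trimethyldodeca-2,6,10-trien-1-ol
Product: 18 (2E,6E,10E)-12-bromo-3,7,11-trimethyldodeca-2,6,10-trien-1-yl tert-butyldimethylsilyl ether
Conditions: CBr4, PPh3, CH2Cl2, −20 °C to 0 °C
Reagents that add atoms: carbon tetrabromide (BrC(Br)(Br)Br)
Why: Appel bromination of a primary allylic alcohol under neutral conditions, which keeps the olefin geometry and the silyl ether.

Step 14
Reactants: 14 phenyl [(1S)-2,6,6-trimethylcyclohex-2-en-1-yl]methyl sulfone; 18 (2E,6E,10E)-12-bromo-3,7,11-trimethyldodeca-2,6,10-trien-1-yl tert-butyldimethylsilyl ether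
Product: 20 (2E,6E,10E)-3,7,11-trimethyl-13-(phenylsulfonyl)-13-[(1S)-2,6,6-trimethylcyclohex-2-en-1-yl]trideca-2,6,10-trien-1-yl tert-butyldimethylsilyl ether, via lithiated sulfone 19 (not isolated)
Conditions: n-BuLi, THF, −78 °C; then 18, DMPU, −78 °C to −20 °C
Reagents that add atoms: none
Why: SN2 alkylation of an α-sulfonyl carbanion by a primary allylic bromide forms C24'–C25'; the sulfonyl carbon ends up homoallylic, so its later reductive removal cannot shift a double bond.

Step 15
Reactants: 20 (2E,6E,10E)-3,7,11-trimethyl-13-(phenylsulfonyl)-13-[(1S)-2,6,6-trimethylcyclohex-2-en-1-yl]trideca-2,6,10-trien-1-yl tert-butyldimethylsilyl ether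
Product: 21 (2E,6E,10E)-3,7,11-trimethyl-13-(phenylsulfonyl)-13-[(1S)-2,6,6-trimethylcyclohex-2-en-1-yl]trideca-2,6,10-trien-1-ol
Conditions: Bu4NF, THF, 0 °C to rt
Reagents that add atoms: none
Why: Fluoride-induced desilylation frees the allylic alcohol at C13' and leaves the sulfone and the olefins untouched.

Step 16
Reactants: 21 (2E,6E,10E)-3,7,11-trimethyl-13-(phenylsulfonyl)-13-[(1S)-2,6,6-trimethylcyclohex-2-en-1-yl]trideca-2,6,10-trien-1-ol
Product: 22 (2E,6E,10E)-1-bromo-3,7,11-trimethyl-13-(phenylsulfonyl)-13-[(1S)-2,6,6-trimethylcyclohex-2-en-1-yl]trideca-2,6,10-triene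
Conditions: CBr4, PPh3, CH2Cl2, −20 °C to 0 °C; used without storage
Reagents that add atoms: carbon tetrabromide (BrC(Br)(Br)Br)
Why: Appel bromination under neutral conditions gives the farnesyl-type primary allylic bromide without touching the acid-sensitive ring olefin.

Step 17
Reactants: 23 menadione (2-methylnaphthalene-1,4-dione)
Product: 25 1,4-dimethoxy-2-methylnaphthalene, via menadiol 24 (not isolated)
Conditions: Na2S2O4, Bu4NBr (cat.), THF/H2O, rt; then KOH, Me2SO4, rt
Reagents that add atoms: dimethyl sulfate (COS(=O)(=O)OC)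
Why: One-pot reductive methylation: dithionite reduces the quinone to the hydroquinone, which is O-methylated under phase transfer (Williamson ether synthesis).

Step 18
Reactants: 25 1,4-dimethoxy-2-methylnaphthalene
Product: 26 2-(chloromethyl)-1,4-dimethoxy-3-methylnaphthalene
Conditions: (CH2O)n, conc. HCl, HCl gas, dioxane, rt
Reagents that add atoms: formaldehyde as paraformaldehyde (C=O); hydrogen chloride (Cl)
Why: Blanc chloromethylation (electrophilic aromatic substitution) should occur at the only free position of the electron-rich dimethoxy ring.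

Step 19
Reactants: 27 (2R)-3-bromo-2-methylpropan-1-ol
Product: 28 (2R)-3-bromo-2-methylpropyl tert-butyldimethylsilyl ether
Conditions: TBSCl, imidazole, CH2Cl2, rt
Reagents that add atoms: tert-butyldimethylsilyl chloride (CC(C)(C)[Si](C)(C)Cl)
Why: Silylation masks the hydroxyl group that becomes C12'–O so that the bromide can be turned into a Grignard reagent.

Step 20
Reactants: 28 (2R)-3-bromo-2-methylpropyl tert-butyldimethylsilyl ether; 29 (6S)-8-bromo-2,6-dimethyloct-2-ene
Product: 31 (2S,6R)-2,6,10-trimethylundec-9-en-1-yl tert-butyldimethylsilyl ether, via Grignard reagent 30 (not isolated)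
Conditions: Mg, BrCH2CH2Br (cat.), THF, 40 °C; then 29, Li2CuCl4 (5 mol%), THF, −20 °C to rt
Reagents that add atoms: none
Why: Kochi-type Li2CuCl4-catalysed coupling of a Grignard reagent with a primary alkyl bromide joins C9'–C10'; C7' and C11' come unchanged from the two chiral-pool partners.

Step 21
Reactants: 31 (2S,6R)-2,6,10-trimethylundec-9-en-1-yl tert-butyldimethylsilyl ether
Product: 33 (4R,8S)-9-[(tert-butyldimethylsilyl)oxy]-4,8-dimethylnonan-1-ol, via aldehyde 32 (not isolated)
Conditions: O3, CH2Cl2/MeOH, −78 °C; then NaBH4, −78 °C to rt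
Reagents that add atoms: ozone ([O-][O+]=O)
Why: Ozonolysis with reductive borohydride work-up cleaves the isopropylidene olefin and delivers the primary alcohol at C4'.

Step 22
Reactants: 33 (4R,8S)-9-[(tert-butyldimethylsilyl)oxy]-4,8-dimethylnonan-1-ol
Product: 34 (2S,6R)-9-iodo-2,6-dimethylnonyl tert-butyldimethylsilyl ether
Conditions: I2, PPh3, imidazole, CH2Cl2, 0 °C
Reagents that add atoms: iodine (II)
Why: Appel-type iodination (Garegg–Samuelsson conditions) of the primary alcohol; the imidazole buffer protects the silyl ether.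

Step 23
Reactants: 34 (2S,6R)-9-iodo-2,6-dimethylnonyl tert-butyldimethylsilyl ether
Product: 35 (2S,6R)-2,6-dimethylundec-10-yn-1-yl tert-butyldimethylsilyl ether
Conditions: LiC≡CH·H2NCH2CH2NH2, DMSO, 10 °C to rt
Reagents that add atoms: lithium acetylide as its ethylenediamine complex ([Li]C#C)
Why: SN2 alkylation of lithium acetylide by the unbranched primary iodide installs C3'≡C2' as a terminal alkyne.

Step 24
Reactants: 35 (2S,6R)-2,6-dimethylundec-10-yn-1-yl tert-butyldimethylsilyl ether; 26 2-(chloromethyl)-1,4-dimethoxy-3-methylnaphthalene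
Product: 37 (2S,6R,10E)-12-(1,4-dimethoxy-3-methylnaphthalen-2-yl)-2,6,10-trimethyldodec-10-en-1-yl tert-butyldimethylsilyl ether, via alkenylalane 36 (not isolated)
Conditions: Me3Al, Cp2ZrCl2 (25 mol%), ClCH2CH2Cl, rt; then 26, NiCl2(PPh3)2 (5 mol%)/n-BuLi (10 mol%), THF, rt
Reagents that add atoms: trimethylaluminium (C[Al](C)C)
Why: Negishi zirconium-catalysed carboalumination adds methyl and aluminium syn across the terminal alkyne (methyl to C3'), and the E-alkenylalane is then cross-coupled with the benzylic chloride under zerovalent nickel catalysis with retention, so C2'=C3' is formed E together with the C1'–C2' bond.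

Step 25
Reactants: 37 (2S,6R,10E)-12-(1,4-dimethoxy-3-methylnaphthalen-2-yl)-2,6,10-trimethyldodec-10-en-1-yl tert-butyldimethylsilyl ether
Product: 38 (2S,6R,10E)-12-(1,4-dimethoxy-3-methylnaphthalen-2-yl)-2,6,10-trimethyldodec-10-en-1-ol
Conditions: Bu4NF, THF, 0 °C to rt
Reagents that add atoms: none
Why: Fluoride-induced desilylation frees the primary alcohol at C12'.

Step 26
Reactants: 38 (2S,6R,10E)-12-(1,4-dimethoxy-3-methylnaphthalen-2-yl)-2,6,10-trimethyldodec-10-en-1-ol
Product: 39 2-[(2E,7R,11S)-12-iodo-3,7,11-trimethyldodec-2-en-1-yl]-1,4-dimethoxy-3-methylnaphthalene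
Conditions: I2, PPh3, imidazole, CH2Cl2, 0 °C
Reagents that add atoms: iodine (II)
Why: Appel-type iodination of the primary alcohol under buffered conditions that spare the olefin and the fully substituted dimethoxy ring.

Step 27
Reactants: 39 2-[(2E,7R,11S)-12-iodo-3,7,11-trimethyldodec-2-en-1-yl]-1,4-dimethoxy-3-methylnaphthalene
Product: 40 1,4-dimethoxy-2-methyl-3-[(2E,7R,11S)-3,7,11-trimethyl-12-(phenylsulfonyl)dodec-2-en-1-yl]naphthalene
Conditions: PhSO2Na, DMF, 60 °C
Reagents that add atoms: sodium benzenesulfinate ([Na+].[O-]S(=O)c1ccccc1)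
Why: SN2 displacement of the primary iodide by the sulfinate through sulfur gives the sulfone without an oxidant and leaves C11' untouched.

Step 28
Reactants: 40 1,4-dimethoxy-2-methyl-3-[(2E,7R,11S)-3,7,11-trimethyl-12-(phenylsulfonyl)dodec-2-en-1-yl]naphthalene; 22 (2E,6E,10E)-1-bromo-3,7,11-trimethyl-13-(phenylsulfonyl)-13-[(1S)-2,6,6-trimethylcyclohex-2-en-1-yl]trideca-2,6,10-triene
Product: 42 bis-sulfone (compound 43 bearing phenylsulfonyl groups at C12' and C25'), via lithiated sulfone 41 (not isolated)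
Conditions: n-BuLi, THF, −78 °C; then 22, DMPU, −78 °C to −20 °C
Reagents that add atoms: none
Why: SN2 alkylation of the α-sulfonyl carbanion by the allylic bromide forms C12'–C13'; the primary CH2SO2Ph of 40 is deprotonated before 22 is added, and the tertiary α-hydrogen at C25' of 22 is far less accessible.

Step 29
Reactants: 42 bis-sulfone (compound 43 bearing phenylsulfonyl groups at C12' and C25')
Product: 43 1,4-dimethoxy-2-methyl-3-[(2E,7R,11S,14E,18E,22E)-3,7,11,15,19,23-hexamethyl-25-[(1S)-2,6,6-trimethylcyclohex-2-en-1-yl]pentacosa-2,14,18,22-tetraen-1-yl]naphthalene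
Conditions: 6% Na(Hg), Na2HPO4, MeOH/THF, −20 °C to rt
Reagents that add atoms: none
Why: Reductive desulfonylation (electron transfer, C–S cleavage, protonation) removes both sulfonyl groups in one operation; neither carbanion is allylic, so no olefin should move.

Step 30
Reactants: 43 1,4-dimethoxy-2-methyl-3-[(2E,7R,11S,14E,18E,22E)-3,7,11,15,19,23-hexamethyl-25-[(1S)-2,6,6-trimethylcyclohex-2-en-1-yl]pentacosa-2,14,18,22-tetraen-1-yl]naphthalene
Product: 44 2-methyl-3-[(2E,7R,11S,14E,18E,22E)-3,7,11,15,19,23-hexamethyl-25-[(1S)-2,6,6-trimethylcyclohex-2-en-1-yl]pentacosa-2,14,18,22-tetraen-1-yl]naphthalene-1,4-dione (CNP0165638.1)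
Conditions: (NH4)2Ce(NO3)6, MeCN/H2O/CH2Cl2, 0 °C
Reagents that add atoms: water (O)
Why: Oxidative demethylation of a hydroquinone dimethyl ether to the quinone with the cerium oxidant, a reaction that spares isolated trisubstituted olefins.

Compound list

1 | (4S)-4-benzyl-1,3-oxazolidin-2-one | O=C1N[C@@H](Cc2ccccc2)CO1 | starting material
2 | 3-methylbut-2-enoyl chloride | CC(C)=CC(=O)Cl | starting material
3 | N-lithio-(4S)-4-benzyl-1,3-oxazolidin-2-one (formed in the flask) | [Li]N1[C@@H](Cc2ccccc2)COC1=O | intermediate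
4 | (4S)-4-benzyl-3-(3-methylbut-2-enoyl)-1,3-oxazolidin-2-one | CC(C)=CC(=O)N1[C@@H](Cc2ccccc2)COC1=O | intermediate
5 | (4S)-4-benzyl-3-(3,3-dimethylhept-6-enoyl)-1,3-oxazolidin-2-one | C=CCCC(C)(C)CC(=O)N1[C@@H](Cc2ccccc2)COC1=O | intermediate
6 | trichlorotitanium (Z)-enolate of 5 (formed in the flask) | C=CCCC(C)(C)/C=C(\O[Ti](Cl)(Cl)Cl)N1[C@@H](Cc2ccccc2)COC1=O | intermediate
7 | (4S)-4-benzyl-3-{(2R)-2-[(benzyloxy)methyl]-3,3-dimethylhept-6-enoyl}-1,3-oxazolidin-2-one | C=CCCC(C)(C)[C@@H](C(=O)N1[C@@H](Cc2ccccc2)COC1=O)COCc1ccccc1 | intermediate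
8 | (2R)-2-[(benzyloxy)methyl]-3,3-dimethylhept-6-enoic acid | C=CCCC(C)(C)[C@@H](C(=O)O)COCc1ccccc1 | intermediate
9 | (3R)-3-[(benzyloxy)methyl]-4,4-dimethyloct-7-en-2-one | C=CCCC(C)(C)[C@@H](C(C)=O)COCc1ccccc1 | intermediate
10 | benzyl (2R)-3,3-dimethyl-2-(prop-1-en-2-yl)hept-6-en-1-yl ether (metathesis precursor) | C=CCCC(C)(C)[C@@H](C(C)=C)COCc1ccccc1 | intermediate
11 | benzyl [(1S)-2,6,6-trimethylcyclohex-2-en-1-yl]methyl ether ((S)-α-cyclogeranyl benzyl ether) | CC1=CCCC(C)(C)[C@@H]1COCc1ccccc1 | intermediate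
12 | [(1S)-2,6,6-trimethylcyclohex-2-en-1-yl]methanol ((S)-α-cyclogeraniol) | CC1=CCCC(C)(C)[C@@H]1CO | intermediate
13 | phenyl [(1S)-2,6,6-trimethylcyclohex-2-en-1-yl]methyl sulfide | CC1=CCCC(C)(C)[C@@H]1CSc1ccccc1 | intermediate
14 | phenyl [(1S)-2,6,6-trimethylcyclohex-2-en-1-yl]methyl sulfone | CC1=CCCC(C)(C)[C@@H]1CS(=O)(=O)c1ccccc1 | intermediate
15 | (2E,6E)-farnesol | CC(C)=CCC/C(C)=C/CC/C(C)=C/CO | starting material
16 | (2E,6E)-farnesyl tert-butyldimethylsilyl ether | CC(C)=CCC/C(C)=C/CC/C(C)=C/CO[Si](C)(C)C(C)(C)C | intermediate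
17 | (2E,6E,10E)-12-[(tert-butyldimethylsilyl)oxy]-2,6,10-trimethyldodeca-2,6,10-trien-1-ol | OC/C(C)=C/CC/C(C)=C/CC/C(C)=C/CO[Si](C)(C)C(C)(C)C | intermediate
18 | (2E,6E,10E)-12-bromo-3,7,11-trimethyldodeca-2,6,10-trien-1-yl tert-butyldimethylsilyl ether | BrC/C(C)=C/CC/C(C)=C/CC/C(C)=C/CO[Si](C)(C)C(C)(C)C | intermediate
19 | α-lithio derivative of sulfone 14, lithium at C25' (formed in the flask) | CC1=CCCC(C)(C)[C@@H]1C([Li])S(=O)(=O)c1ccccc1 | intermediate
20 | (2E,6E,10E)-3,7,11-trimethyl-13-(phenylsulfonyl)-13-[(1S)-2,6,6-trimethylcyclohex-2-en-1-yl]trideca-2,6,10-trien-1-yl tert-butyldimethylsilyl ether (C25' epimers) | CC1=CCCC(C)(C)[C@@H]1C(S(=O)(=O)c1ccccc1)C/C(C)=C/CC/C(C)=C/CC/C(C)=C/CO[Si](C)(C)C(C)(C)C | intermediate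
21 | (2E,6E,10E)-3,7,11-trimethyl-13-(phenylsulfonyl)-13-[(1S)-2,6,6-trimethylcyclohex-2-en-1-yl]trideca-2,6,10-trien-1-ol (C25' epimers) | CC1=CCCC(C)(C)[C@@H]1C(S(=O)(=O)c1ccccc1)C/C(C)=C/CC/C(C)=C/CC/C(C)=C/CO | intermediate
22 | (2E,6E,10E)-1-bromo-3,7,11-trimethyl-13-(phenylsulfonyl)-13-[(1S)-2,6,6-trimethylcyclohex-2-en-1-yl]trideca-2,6,10-triene (C25' epimers) | CC1=CCCC(C)(C)[C@@H]1C(S(=O)(=O)c1ccccc1)C/C(C)=C/CC/C(C)=C/CC/C(C)=C/CBr | intermediate
23 | menadione (2-methylnaphthalene-1,4-dione) | CC1=CC(=O)c2ccccc2C1=O | starting material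
24 | 2-methylnaphthalene-1,4-diol (menadiol, formed in the flask) | Cc1cc(O)c2ccccc2c1O | intermediate
25 | 1,4-dimethoxy-2-methylnaphthalene | COc1cc(C)c(OC)c2ccccc12 | intermediate
26 | 2-(chloromethyl)-1,4-dimethoxy-3-methylnaphthalene | COc1c(C)c(CCl)c(OC)c2ccccc12 | intermediate
27 | (2R)-3-bromo-2-methylpropan-1-ol | OC[C@@H](C)CBr | starting material
28 | (2R)-3-bromo-2-methylpropyl tert-butyldimethylsilyl ether | CC(C)(C)[Si](C)(C)OC[C@@H](C)CBr | intermediate
29 | (6S)-8-bromo-2,6-dimethyloct-2-ene ((S)-citronellyl bromide) | BrCC[C@@H](C)CCC=C(C)C | starting material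
30 | bromo{(2R)-3-[(tert-butyldimethylsilyl)oxy]-2-methylpropyl}magnesium (formed in the flask) | CC(C)(C)[Si](C)(C)OC[C@@H](C)C[Mg]Br | intermediate
31 | (2S,6R)-2,6,10-trimethylundec-9-en-1-yl tert-butyldimethylsilyl ether | CC(C)(C)[Si](C)(C)OC[C@@H](C)CCC[C@@H](C)CCC=C(C)C | intermediate
32 | (4R,8S)-9-[(tert-butyldimethylsilyl)oxy]-4,8-dimethylnonanal (formed in the flask) | CC(C)(C)[Si](C)(C)OC[C@@H](C)CCC[C@@H](C)CCC=O | intermediate
33 | (4R,8S)-9-[(tert-butyldimethylsilyl)oxy]-4,8-dimethylnonan-1-ol | CC(C)(C)[Si](C)(C)OC[C@@H](C)CCC[C@@H](C)CCCO | intermediate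
34 | (2S,6R)-9-iodo-2,6-dimethylnonyl tert-butyldimethylsilyl ether | CC(C)(C)[Si](C)(C)OC[C@@H](C)CCC[C@@H](C)CCCI | intermediate
35 | (2S,6R)-2,6-dimethylundec-10-yn-1-yl tert-butyldimethylsilyl ether | CC(C)(C)[Si](C)(C)OC[C@@H](C)CCC[C@@H](C)CCCC#C | intermediate
36 | dimethyl{(1E,6R,10S)-11-[(tert-butyldimethylsilyl)oxy]-2,6,10-trimethylundec-1-en-1-yl}alumane (formed in the flask) | CC(C)(C)[Si](C)(C)OC[C@@H](C)CCC[C@@H](C)CCC/C(C)=C/[Al](C)C | intermediate
37 | (2S,6R,10E)-12-(1,4-dimethoxy-3-methylnaphthalen-2-yl)-2,6,10-trimethyldodec-10-en-1-yl tert-butyldimethylsilyl ether | CC(C)(C)[Si](C)(C)OC[C@@H](C)CCC[C@@H](C)CCC/C(C)=C/Cc1c(C)c(OC)c2ccccc2c1OC | intermediate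
38 | (2S,6R,10E)-12-(1,4-dimethoxy-3-methylnaphthalen-2-yl)-2,6,10-trimethyldodec-10-en-1-ol | OC[C@@H](C)CCC[C@@H](C)CCC/C(C)=C/Cc1c(C)c(OC)c2ccccc2c1OC | intermediate
39 | 2-[(2E,7R,11S)-12-iodo-3,7,11-trimethyldodec-2-en-1-yl]-1,4-dimethoxy-3-methylnaphthalene | IC[C@@H](C)CCC[C@@H](C)CCC/C(C)=C/Cc1c(C)c(OC)c2ccccc2c1OC | intermediate
40 | 1,4-dimethoxy-2-methyl-3-[(2E,7R,11S)-3,7,11-trimethyl-12-(phenylsulfonyl)dodec-2-en-1-yl]naphthalene | O=S(=O)(c1ccccc1)C[C@@H](C)CCC[C@@H](C)CCC/C(C)=C/Cc1c(C)c(OC)c2ccccc2c1OC | intermediate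
41 | α-lithio derivative of sulfone 40, lithium at C12' (formed in the flask) | [Li]C(S(=O)(=O)c1ccccc1)[C@@H](C)CCC[C@@H](C)CCC/C(C)=C/Cc1c(C)c(OC)c2ccccc2c1OC | intermediate
42 | bis-sulfone: compound 43 bearing phenylsulfonyl groups at C12' and C25' (epimers at both) | CC1=CCCC(C)(C)[C@@H]1C(S(=O)(=O)c1ccccc1)C/C(C)=C/CC/C(C)=C/CC/C(C)=C/CC(S(=O)(=O)c1ccccc1)[C@@H](C)CCC[C@@H](C)CCC/C(C)=C/Cc1c(C)c(OC)c2ccccc2c1OC | intermediate
43 | 1,4-dimethoxy-2-methyl-3-[(2E,7R,11S,14E,18E,22E)-3,7,11,15,19,23-hexamethyl-25-[(1S)-2,6,6-trimethylcyclohex-2-en-1-yl]pentacosa-2,14,18,22-tetraen-1-yl]naphthalene | CC1=CCCC(C)(C)[C@@H]1CC/C(C)=C/CC/C(C)=C/CC/C(C)=C/CC[C@@H](C)CCC[C@@H](C)CCC/C(C)=C/Cc1c(C)c(OC)c2ccccc2c1OC | intermediate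
44 | 2-methyl-3-[(2E,7R,11S,14E,18E,22E)-3,7,11,15,19,23-hexamethyl-25-[(1S)-2,6,6-trimethylcyclohex-2-en-1-yl]pentacosa-2,14,18,22-tetraen-1-yl]naphthalene-1,4-dione (CNP0165638.1) | CC1=CCCC(C)(C)[C@@H]1CC/C(C)=C/CC/C(C)=C/CC/C(C)=C/CC[C@@H](C)CCC[C@@H](C)CCC/C(C)=C/CC1=C(C)C(=O)c2ccccc2C1=O | target

Total step count: 30.
Longest linear sequence: 16 steps (steps 1–10, 14–16 and 28–30).

Steps most likely to fail

Step 7 (ring-closing metathesis). The alkylidene formed at C28' may be slow to engage the hindered isopropenyl group, so that intermolecular cross-metathesis, or hydride-induced migration of the terminal olefin followed by closure of a smaller ring, competes. The fallback forms the same C27'=C28' bond by reductive carbonyl coupling. It sets out from ketone 9, whose only olefin would be cleaved by ozonolysis (O3, CH2Cl2, −78 °C; PPh3) to the keto aldehyde (5R)-5-[(benzyloxy)methyl]-4,4-dimethyl-6-oxoheptanal F1. An intramolecular McMurry coupling with low-valent titanium (TiCl3(DME)1.5, Zn–Cu couple, DME, reflux, slow addition) would then close the cyclohexene under non-basic conditions, and the route is rejoined at 11.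

Step 3 (alkoxymethylation of the hindered enolate). Carbon–carbon bond formation at the neopentyl-type enolate carbon may be slow, so that the chloromethyl ether is consumed by Lewis-acid decomposition and facial control erodes. The fallback replaces the alkylation by an aldol-type addition to the smallest possible electrophile and separates the protection from the stereo-defining event. It sets out from 5: the same enolate 6 would be treated with s-trioxane and additional TiCl4 (monomeric formaldehyde) to give (4S)-4-benzyl-3-[(2R)-2-(hydroxymethyl)-3,3-dimethylhept-6-enoyl]-1,3-oxazolidin-2-one F2. Its primary alcohol would be benzylated without base (benzyl 2,2,2-trichloroacetimidate, TfOH cat., CH2Cl2/cyclohexane, 0 °C), and the route is rejoined at 7.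

Step 24 (carboalumination and nickel coupling). Transfer of the alkenyl group from aluminium to the congested benzylnickel intermediate may be slow, so that homocoupling of the benzylic chloride and protodemetallation of the alane take over. The fallback inverts the polarity of the two partners. It sets out from alkyne 35: carboalumination as before and iodinolysis of alane 36 (I2, THF, −30 °C) would give tert-butyl{[(2S,6R,10E)-11-iodo-2,6,10-trimethylundec-10-en-1-yl]oxy}dimethylsilane F3. Chloride 26 would be converted with zinc dust and LiCl in THF into [(1,4-dimethoxy-3-methylnaphthalen-2-yl)methyl]zinc chloride F4. A Negishi coupling of F3 with F4 (Pd(PPh3)4, THF, rt to 50 °C) would form C1'–C2' with retention of the E geometry, and the route is rejoined at 37.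

Further compounds

F1 | step 7 | (5R)-5-[(benzyloxy)methyl]-4,4-dimethyl-6-oxoheptanal | O=CCCC(C)(C)[C@@H](C(C)=O)COCc1ccccc1
F2 | step 3 | (4S)-4-benzyl-3-[(2R)-2-(hydroxymethyl)-3,3-dimethylhept-6-enoyl]-1,3-oxazolidin-2-one | C=CCCC(C)(C)[C@@H](C(=O)N1[C@@H](Cc2ccccc2)COC1=O)CO
F3 | step 24 | tert-butyl{[(2S,6R,10E)-11-iodo-2,6,10-trimethylundec-10-en-1-yl]oxy}dimethylsilane | CC(C)(C)[Si](C)(C)OC[C@@H](C)CCC[C@@H](C)CCC/C(C)=C/I
F4 | step 24 | [(1,4-dimethoxy-3-methylnaphthalen-2-yl)methyl]zinc chloride | COc1c(C)c(C[Zn]Cl)c(OC)c2ccccc12
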